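**Retrosynthetic overview**

- The target is a diaryl ether joining C-6 of unit A (7-hydroxycoumarin) to C-5 of unit B (6,7-dihydroxycoumarin). The last operations are dehydrogenation of C3–C4 in unit A and cleavage of three methyl ethers.
- The strategy rests on one feature of unit A: the lactone oxygen O-1 sits on C-8a, which is para to the ether carbon C-6. The O-1–C-8a bond is therefore cut by a retro-Baeyer–Villiger step to a 1-indanone whose C-1 ketone is para to indanone C-5.
- The same ketone activates a fluoride at indanone C-5, so the ether C–O bond is cut there (SNAr) to 5-hydroxy-6,7-dimethoxycoumarin and 5-fluoro-6-methoxy-1-indanone.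
- Unit B comes from 3,4,5-trimethoxyphenol by ortho-formylation, O-chloroacetylation, BCl3 demethylation ortho to the aldehyde and intramolecular Wittig closure.
- Ring order: the pyranone ring of unit B closes first (step 4), then the pyranone ring of unit A forms by ring expansion of the cyclopentanone (step 6).

Key step: step 6

Remark: unit B is closed to the coumarin before the ether bond is made, because an aryl aldehyde would condense with the enolisable indanone (Claisen–Schmidt) under the carbonate conditions of the ether formation; compounds 1, 3 and 9 are taken as purchased.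

**Route**

Step 1
Reactants: 1 3,4,5-trimethoxyphenol
Product: 2 6-hydroxy-2,3,4-trimethoxybenzaldehyde
Conditions: MgCl2, Et3N, (CH2O)n, MeCN, reflux; then aq HCl
Reagents that add atoms: paraformaldehyde (as formaldehyde), C=O
Why: Casnati–Skattebøl ortho-formylation, in which the magnesium phenoxide delivers formaldehyde to the carbon ortho to oxygen and a second formaldehyde oxidises the benzylic alkoxide to the aldehyde; the two ortho positions of 1 are equivalent by symmetry, so only one product can form.

Step 2
Reactants: 2 6-hydroxy-2,3,4-trimethoxybenzaldehyde; 3 chloroacetyl chloride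
Product: 4 2-formyl-3,4,5-trimethoxyphenyl chloroacetate
Conditions: pyridine, CH2Cl2, 0 °C → rt
Reagents that add atoms: none
Why: O-acylation of the phenol with pyridine as nucleophilic catalyst places the two carbons that become C-2 and C-3 of unit B on the oxygen that becomes O-1, and masks that oxygen as an ester for the next step.

Step 3
Reactants: 4 2-formyl-3,4,5-trimethoxyphenyl chloroacetate
Product: 5 2-formyl-3-hydroxy-4,5-dimethoxyphenyl chloroacetate
Conditions: BCl3 (1.2 equiv), CH2Cl2, −78 → 0 °C; cold dilute HCl
Reagents that add atoms: none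
Why: Chelation-controlled demethylation, in which BCl3 binds the aldehyde oxygen and the one methoxy oxygen ortho to it in a six-membered chelate and chloride removes only that methyl group; the other methoxy groups and the aryl ester cannot chelate in this way and should stay intact at low temperature.

Step 4
Reactants: 5 2-formyl-3-hydroxy-4,5-dimethoxyphenyl chloroacetate
Product: 8 5-hydroxy-6,7-dimethoxy-2H-chromen-2-one (5-hydroxy-6,7-dimethoxycoumarin), via phosphonium chloride 6 (not isolated), via ester ylide 7 (not isolated)
Conditions: PPh3, MeCN, 60 °C; then Et3N, rt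
Reagents that add atoms: none
Why: SN2 quaternisation of PPh3 by the α-chloro ester, deprotonation to the ester-stabilised ylide and intramolecular Wittig olefination with the ortho aldehyde close the pyranone ring with its necessarily cis C3=C4 bond; because the ester oxygen is already fixed, only the 5-hydroxy-6,7-dimethoxy isomer can form.

Step 5
Reactants: 8 5-hydroxy-6,7-dimethoxy-2H-chromen-2-one; 9 5-fluoro-6-methoxy-1-indanone
Product: 10 5-[(6-methoxy-1-oxo-2,3-dihydro-1H-inden-5-yl)oxy]-6,7-dimethoxy-2H-chromen-2-one
Conditions: K2CO3, DMF, 110 °C, N2; dilute HCl work-up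
Reagents that add atoms: none
Why: SNAr, in which the phenoxide of 8 adds to C-5 of 9, the Meisenheimer anion is stabilised by the para C-1 ketone and fluoride leaves; neither partner carries an aldehyde, so the indanone has no condensation partner, and any lactone opened by adventitious hydroxide should reclose on acidification.

Step 6
Reactants: 10 5-[(6-methoxy-1-oxo-2,3-dihydro-1H-inden-5-yl)oxy]-6,7-dimethoxy-2H-chromen-2-one
Product: 11 5-[(7-methoxy-2-oxo-3,4-dihydro-2H-chromen-6-yl)oxy]-6,7-dimethoxy-2H-chromen-2-one
Conditions: mCPBA (2 equiv), TFA (1 equiv), CH2Cl2, 0 °C → rt, dark; aq Na2S2O3/NaHCO3 wash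
Reagents that add atoms: mCPBA (3-chloroperoxybenzoic acid), OOC(=O)c1cccc(Cl)c1
Why: The acid-activated ketone adds the peracid to give the tetrahedral Criegee adduct, and the aryl carbon C-7a shifts from carbon to oxygen as 3-chlorobenzoate leaves, so that oxygen is inserted between C-7a and C-1 (Baeyer–Villiger oxidation). The closest known reaction type is the peracid ring expansion of alkoxy-substituted 1-indanones to 3,4-dihydrocoumarins. The six-membered lactone ring of unit A is closed by ring expansion of the five-membered ketone through this 1,2-aryl shift, not by a cyclisation, and no stereocentre is formed. The step needs migration of the aryl carbon in preference to the C-2 methylene, and the aryloxy oxygen para to C-7a secures this by stabilising the positive charge that develops in the migrating ring. It also needs chemoselectivity against unit B, which has no ketone and whose C3=C4 bond is conjugated to the lactone carbonyl and too electron-poor for an electrophilic peracid.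

Step 7
Reactants: 11 5-[(7-methoxy-2-oxo-3,4-dihydro-2H-chromen-6-yl)oxy]-6,7-dimethoxy-2H-chromen-2-one
Product: 12 6,7-dimethoxy-5-[(7-methoxy-2-oxo-2H-chromen-6-yl)oxy]-2H-chromen-2-one
Conditions: DDQ (2.5 equiv), 1,4-dioxane, reflux
Reagents that add atoms: none
Why: DDQ dehydrogenation of a 3,4-dihydrocoumarin, in which hydride is abstracted from benzylic C-4 (cation stabilised by O-1 ortho and the 7-methoxy group para to C-4a) and the C-3 proton is then lost to give the conjugated coumarin; unit B is already unsaturated.

Step 8
Reactants: 12 6,7-dimethoxy-5-[(7-methoxy-2-oxo-2H-chromen-6-yl)oxy]-2H-chromen-2-one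
Product: 13 6,7-dihydroxy-5-[(7-hydroxy-2-oxo-2H-chromen-6-yl)oxy]-2H-chromen-2-one (CNP0197949.0)
Conditions: BBr3 (8 equiv), CH2Cl2, −78 °C → rt; H2O quench, degassed solvents for work-up
Reagents that add atoms: none
Why: BBr3 O-demethylation, in which each methoxy oxygen is complexed by boron and bromide attacks the methyl carbon (SN2); the diaryl ether offers no sp3 carbon and should survive, and the two lactones are stable to the reagent.

**Compound list**

1 | 3,4,5-trimethoxyphenol | COc1cc(O)cc(OC)c1OC | starting material
2 | 6-hydroxy-2,3,4-trimethoxybenzaldehyde | O=Cc1c(O)cc(OC)c(OC)c1OC | intermediate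
3 | chloroacetyl chloride | ClCC(Cl)=O | starting material
4 | 2-formyl-3,4,5-trimethoxyphenyl chloroacetate | O=Cc1c(OC(=O)CCl)cc(OC)c(OC)c1OC | intermediate
5 | 2-formyl-3-hydroxy-4,5-dimethoxyphenyl chloroacetate | O=Cc1c(OC(=O)CCl)cc(OC)c(OC)c1O | intermediate
6 | [2-(2-formyl-3-hydroxy-4,5-dimethoxyphenoxy)-2-oxoethyl]triphenylphosphonium chloride (not isolated) | O=Cc1c(OC(=O)C[P+](c2ccccc2)(c2ccccc2)c2ccccc2)cc(OC)c(OC)c1O.[Cl-] | intermediate
7 | 2-formyl-3-hydroxy-4,5-dimethoxyphenyl (triphenylphosphoranylidene)acetate (not isolated) | O=Cc1c(OC(=O)C=P(c2ccccc2)(c2ccccc2)c2ccccc2)cc(OC)c(OC)c1O | intermediate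
8 | 5-hydroxy-6,7-dimethoxy-2H-chromen-2-one | COc1cc2oc(=O)ccc2c(O)c1OC | intermediate
9 | 5-fluoro-6-methoxy-1-indanone | COc1cc2c(cc1F)CCC2=O | starting material
10 | 5-[(6-methoxy-1-oxo-2,3-dihydro-1H-inden-5-yl)oxy]-6,7-dimethoxy-2H-chromen-2-one | COc1cc2c(cc1Oc1c(OC)c(OC)cc3oc(=O)ccc13)CCC2=O | intermediate
11 | 5-[(7-methoxy-2-oxo-3,4-dihydro-2H-chromen-6-yl)oxy]-6,7-dimethoxy-2H-chromen-2-one | COc1cc2OC(=O)CCc2cc1Oc1c(OC)c(OC)cc2oc(=O)ccc12 | intermediate
12 | 6,7-dimethoxy-5-[(7-methoxy-2-oxo-2H-chromen-6-yl)oxy]-2H-chromen-2-one | COc1cc2oc(=O)ccc2cc1Oc1c(OC)c(OC)cc2oc(=O)ccc12 | intermediate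
13 | 6,7-dihydroxy-5-[(7-hydroxy-2-oxo-2H-chromen-6-yl)oxy]-2H-chromen-2-one | O=c1ccc2cc(Oc3c(O)c(O)cc4oc(=O)ccc34)c(O)cc2o1 | target

**Step count and risks**

Total step count: 8. Longest linear sequence: 8 steps (1 → 13); 3 and 9 enter as purchased partners.

Steps most likely to fail:

1. Step 6 (key ring expansion). Addition of the peracid to the donor-substituted aryl ketone may be slow, so that electrophilic hydroxylation of the alkoxy-rich rings or migration of the methylene carbon competes. The fallback sets out from 8 and comes back at 12, bringing the lactone ring of unit A in preformed. Purchased 5-bromo-2-hydroxy-4-methoxybenzaldehyde F1 would be heated with ethyl (triphenylphosphoranylidene)acetate in N,N-diethylaniline at reflux. The Wittig product, ethyl (E)-3-(5-bromo-2-hydroxy-4-methoxyphenyl)prop-2-enoate F2 (not isolated), should isomerise and lactonise in the hot solvent to 6-bromo-7-methoxycoumarin F3. Ullmann-type coupling of 8 with F3 (CuI, picolinic acid, K3PO4, DMSO, 100 °C) should then give 12 and bypass steps 5 to 7.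

2. Step 5 (ether formation). The fluoride is activated by a single para ketone and carries an ortho methoxy group, and the phenoxide is flanked on both sides. Addition may therefore be slow, and at the temperature then needed the indanone may self-condense or the lactone may open. The fallback sets out from 8 and comes back at 10: copper-catalysed Ullmann coupling of 8 with purchased 5-bromo-6-methoxy-1-indanone F4 (CuI, picolinic acid, K3PO4, DMSO, 90 °C). It does not depend on ketone activation, and the ketone is kept for step 6.

3. Step 7 (dehydrogenation). Hydride abstraction from C-4 may be slow, so that prolonged heating leads to oxidative degradation of the alkoxy-rich rings or to opening of the aryl ester lactone. The fallback sets out from 11 and comes back at 12. Radical bromination at benzylic C-4 (NBS, AIBN, PhCF3, 80 °C) should give racemic 5-[(4-bromo-7-methoxy-2-oxo-3,4-dihydro-2H-chromen-6-yl)oxy]-6,7-dimethoxy-2H-chromen-2-one F5. Elimination of HBr with Et3N in CH2Cl2 at rt should then give 12.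

**Further compounds**

F1 | step 6 | 5-bromo-2-hydroxy-4-methoxybenzaldehyde (purchased) | O=Cc1cc(Br)c(OC)cc1O
F2 | step 6 | ethyl (E)-3-(5-bromo-2-hydroxy-4-methoxyphenyl)prop-2-enoate (not isolated) | CCOC(=O)/C=C/c1cc(Br)c(OC)cc1O
F3 | step 6 | 6-bromo-7-methoxy-2H-chromen-2-one | COc1cc2oc(=O)ccc2cc1Br
F4 | step 5 | 5-bromo-6-methoxy-1-indanone (purchased) | COc1cc2c(cc1Br)CCC2=O
F5 | step 7 | 5-[(4-bromo-7-methoxy-2-oxo-3,4-dihydro-2H-chromen-6-yl)oxy]-6,7-dimethoxy-2H-chromen-2-one (racemic) | COc1cc2OC(=O)CC(Br)c2cc1Oc1c(OC)c(OC)cc2oc(=O)ccc12
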